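## Retrosynthetic overview

1. The aldehyde comes from a neopentyl PMB ether. The 12-membered ring is opened at the C(sp2)–C(sp3) bond next to one ring alkene: an intramolecular B-alkyl Suzuki–Miyaura coupling of an alkenyl bromide with the 9-BBN adduct of a terminal diene, on two arms that sit trans on the cyclohexane.
2. The spiro-oxirane comes from the ketone and a sulfonium methylide. The dienyl arm comes from a Negishi coupling of a 2-bromoethyl ketone with (3Z)-4-iodopenta-1,3-diene, itself made from ethyl but-2-ynoate by anti hydroiodination.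
3. The three contiguous ring stereocentres come from a Stork–Danheiser transposition, an anti conjugate addition of the homoprenyl group and an axial enolate alkylation, all relayed from one α′ stereocentre.
4. That stereocentre comes from a palladium-catalysed asymmetric allylic alkylation of the silyl dienol ether of 3-isobutoxycyclohexenone with a (Z)-3-bromobut-2-enyl carbonate (new step).
5. Ring order: cyclohexane (bought as cyclohexane-1,3-dione), then oxirane, then the 12-membered carbocycle.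

Assumption: the SMILES is read literally (both ring alkenes Z, the two macrocycle arms trans on the six-membered ring); locants are those of each compound's own name; the ligand antipode in step 5 is fixed by a first screen. Stereochemical outcomes are predictions from the models named in each step.

## Route

Step 1
Reactants: 1 but-2-yn-1-ol
Product: 3 (2Z)-3-bromobut-2-en-1-ol, via sodium alkenylalanate 2 (not isolated)
Conditions: NaAlH2(OCH2CH2OCH3)2, THF, 0 °C to rt; then N-bromosuccinimide, −78 °C; aq. potassium sodium tartrate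
Reagents that add atoms: N-bromosuccinimide (O=C1CCC(=O)N1Br)
Why: Hydroxyl-directed trans-hydroalumination of the propargylic alcohol puts aluminium on C-3 in a five-membered alanate, and bromodealumination with retention gives the Z bromide (Corey-type hydroalumination/halogenation).

Step 2
Reactants: 3 (2Z)-3-bromobut-2-en-1-ol
Product: 4 (2Z)-3-bromobut-2-en-1-yl methyl carbonate
Conditions: ClCO2Me, pyridine, CH2Cl2, 0 °C
Reagents that add atoms: methyl chloroformate (COC(=O)Cl)
Why: Simple O-acylation of the allylic alcohol (carbonate formation) gives the ionisable allyl partner without touching the alkene geometry.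

Step 3
Reactants: 5 cyclohexane-1,3-dione
Product: 6 3-(2-methylpropoxy)cyclohex-2-en-1-one
Conditions: i-BuOH, TsOH·H2O (cat.), toluene, reflux, Dean–Stark
Reagents that add atoms: 2-methylpropan-1-ol (CC(C)CO)
Why: Acid-catalysed vinylogous ester formation driven by azeotropic removal of water.

Step 4
Reactants: 6 3-(2-methylpropoxy)cyclohex-2-en-1-one
Product: 8 trimethyl{[5-(2-methylpropoxy)cyclohexa-1,5-dien-1-yl]oxy}silane, via lithium dienolate 7 (not isolated)
Conditions: LiN(i-Pr)2, THF, −78 °C; then Me3SiCl, −78 °C to rt; distil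
Reagents that add atoms: chlorotrimethylsilane (C[Si](C)(C)Cl)
Why: Kinetic α′-deprotonation of the vinylogous ester and O-silylation give the cross-conjugated 2-silyloxydiene (silyl enol ether formation).

Step 5
Reactants: 8 trimethyl{[5-(2-methylpropoxy)cyclohexa-1,5-dien-1-yl]oxy}silane; 4 (2Z)-3-bromobut-2-en-1-yl methyl carbonate
Product: 9 (6R)-6-[(2Z)-3-bromobut-2-en-1-yl]-3-(2-methylpropoxy)cyclohex-2-en-1-one
Conditions: Pd2(dba)3·CHCl3 (2.5 mol %; dba = dibenzylideneacetone), (R,R)-ANDEN-phenyl Trost ligand (6 mol %), Bu4N[Ph3SiF2] (20 mol %), toluene, 0 °C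
Reagents that add atoms: none
Why: Proposed new method: a fluoride-initiated palladium-catalysed asymmetric allylic alkylation in which the silyl dienol ether of a vinylogous ester is allylated by a (Z)-3-bromo-3-methylallyl carbonate to set a tertiary α′ stereocentre (6R, ligand antipode chosen by screening); zerovalent palladium should ionise the allylic C–O bond much faster than it inserts into the hindered trisubstituted C(sp2)–Br bond, the methoxide released on decarboxylation desilylates 8 so the enolate appears only as fast as the π-allyl complex (little free base, so little racemisation or double allylation), attack goes to the CH2 terminus inside the chiral pocket, and the Z geometry should survive because syn/anti exchange would need an η1 complex at the fully substituted bromine-bearing terminus; closest known reactions are the Trost asymmetric allylic alkylation of ketone enolates and enol carbonates and the Stoltz silyl enol ether variant of the Tsuji allylation.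

Step 6
Reactants: 9 (6R)-6-[(2Z)-3-bromobut-2-en-1-yl]-3-(2-methylpropoxy)cyclohex-2-en-1-one
Product: 11 (4R)-4-[(2Z)-3-bromobut-2-en-1-yl]-3-{[(4-methoxyphenyl)methoxy]methyl}cyclohex-2-en-1-one, via lithium alkoxide adduct 10 (not isolated)
Conditions: Bu3SnCH2OPMB, n-BuLi, THF, −78 °C; CeCl3; 9, −78 °C; then 1 M HCl, THF, rt
Reagents that add atoms: tributyl{[(4-methoxyphenyl)methoxy]methyl}stannane (CCCC[Sn](CCCC)(CCCC)COCc1ccc(OC)cc1)
Why: Stork–Danheiser sequence: 1,2-addition of the α-alkoxymethyl organometallic (tin–lithium exchange, cerium to suppress enolisation) and acid-promoted hydrolysis with 1,3-carbonyl transposition; the stereocentre is untouched and becomes C-4.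

Step 7
Reactants: 11 (4R)-4-[(2Z)-3-bromobut-2-en-1-yl]-3-{[(4-methoxyphenyl)methoxy]methyl}cyclohex-2-en-1-one; 12 5-bromo-2-methylpent-2-ene
Product: 14 {[(3S,4R)-4-[(2Z)-3-bromobut-2-en-1-yl]-3-{[(4-methoxyphenyl)methoxy]methyl}-3-(4-methylpent-3-en-1-yl)cyclohex-1-en-1-yl]oxy}trimethylsilane, via homoprenylmagnesium bromide 13 (not isolated)
Conditions: 12, Mg, THF; then CuBr·SMe2 (10 mol %), Me3SiCl, HMPA, 11, THF, −78 °C; Et3N quench
Reagents that add atoms: chlorotrimethylsilane (C[Si](C)(C)Cl)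
Why: Copper-catalysed, Me3SiCl-accelerated conjugate addition (Kuwajima–Nakamura conditions) to the β,β-disubstituted enone; A(1,2) strain holds the C-4 arm pseudoaxial and the homoprenyl group enters anti to it, setting the quaternary carbon (3S).

Step 8
Reactants: 15 2-bromoethanol
Product: 16 2-bromoethyl trifluoromethanesulfonate
Conditions: (CF3SO2)2O, pyridine, CH2Cl2, −20 °C
Reagents that add atoms: trifluoromethanesulfonic anhydride (O=S(=O)(OS(=O)(=O)C(F)(F)F)C(F)(F)F)
Why: O-triflation of the primary alcohol gives a two-carbon electrophile reactive enough for a hindered enolate while keeping the bromide as the later coupling handle.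

Step 9
Reactants: 14 {[(3S,4R)-4-[(2Z)-3-bromobut-2-en-1-yl]-3-{[(4-methoxyphenyl)methoxy]methyl}-3-(4-methylpent-3-en-1-yl)cyclohex-1-en-1-yl]oxy}trimethylsilane; 16 2-bromoethyl trifluoromethanesulfonate
Product: 18 (2R,3S,4R)-2-(2-bromoethyl)-4-[(2Z)-3-bromobut-2-en-1-yl]-3-{[(4-methoxyphenyl)methoxy]methyl}-3-(4-methylpent-3-en-1-yl)cyclohexan-1-one, via lithium enolate 17 (not isolated)
Conditions: MeLi, THF, 0 °C; then 16, −78 to −30 °C
Reagents that add atoms: none
Why: Regiospecific enolate generation from the silyl enol ether (House method) and C-alkylation by the primary triflate; axial attack anti to the pseudoaxial CH2OPMB group, on the face free of a 1,3-diaxial clash with the C-4 arm, gives the 2,4-trans ketone (2R).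

Step 10
Reactants: 19 ethyl but-2-ynoate
Product: 20 ethyl (2Z)-3-iodobut-2-enoate
Conditions: NaI, AcOH, 115 °C, 1.5 h
Reagents that add atoms: sodium iodide ([Na+].[I-])
Why: Conjugate addition of iodide to the ynoate and anti protonation in acetic acid (formal anti hydroiodination) give the Z iodoenoate, with iodine cis to the ester, under kinetic control.

Step 11
Reactants: 20 ethyl (2Z)-3-iodobut-2-enoate
Product: 21 (2Z)-3-iodobut-2-en-1-ol
Conditions: i-Bu2AlH (2.2 equiv), CH2Cl2, −78 to 0 °C; aq. potassium sodium tartrate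
Reagents that add atoms: none
Why: 1,2-Reduction of the α,β-unsaturated ester by the aluminium hydride gives the allylic alcohol without touching the alkenyl iodide or its geometry.

Step 12
Reactants: 21 (2Z)-3-iodobut-2-en-1-ol
Product: 22 (2Z)-3-iodobut-2-enal
Conditions: MnO2, CH2Cl2, rt, dark
Reagents that add atoms: none
Why: Mild allylic oxidation with MnO2; the enal is kept dark and used at once to avoid Z/E isomerisation.

Step 13
Reactants: 22 (2Z)-3-iodobut-2-enal
Product: 23 (3Z)-4-iodopenta-1,3-diene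
Conditions: Ph3PCH3Br, KN(SiMe3)2, THF, −78 to 0 °C; kept as a cold solution
Reagents that add atoms: methyltriphenylphosphonium bromide ([Br-].C[P+](c1ccccc1)(c1ccccc1)c1ccccc1)
Why: Wittig methylenation of the aldehyde is faster than any reaction at the alkenyl iodide, whose geometry is carried over.

Step 14
Reactants: 18 (2R,3S,4R)-2-(2-bromoethyl)-4-[(2Z)-3-bromobut-2-en-1-yl]-3-{[(4-methoxyphenyl)methoxy]methyl}-3-(4-methylpent-3-en-1-yl)cyclohexan-1-one; 23 (3Z)-4-iodopenta-1,3-diene
Product: 25 (2R,3S,4R)-4-[(2Z)-3-bromobut-2-en-1-yl]-3-{[(4-methoxyphenyl)methoxy]methyl}-2-[(3Z)-3-methylhexa-3,5-dien-1-yl]-3-(4-methylpent-3-en-1-yl)cyclohexan-1-one, via alkylzinc bromide 24 (not isolated)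
Conditions: Zn dust, LiCl, THF, 45 °C; then 23, PdCl2(dppf) (5 mol %; dppf = 1,1'-bis(diphenylphosphino)ferrocene), THF, rt
Reagents that add atoms: none
Why: LiCl-promoted zinc insertion into the primary C–Br bond (Knochel) then Negishi coupling; palladium inserts into the alkenyl C–I bond of 23 in preference to the alkenyl bromide, and the C(sp3)–C(sp2) bond forms with retention, giving the Z trisubstituted alkene.

Step 15
Reactants: 25 (2R,3S,4R)-4-[(2Z)-3-bromobut-2-en-1-yl]-3-{[(4-methoxyphenyl)methoxy]methyl}-2-[(3Z)-3-methylhexa-3,5-dien-1-yl]-3-(4-methylpent-3-en-1-yl)cyclohexan-1-one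
Product: 26 (3S,4R,5S,6R)-6-[(2Z)-3-bromobut-2-en-1-yl]-5-{[(4-methoxyphenyl)methoxy]methyl}-4-[(3Z)-3-methylhexa-3,5-dien-1-yl]-5-(4-methylpent-3-en-1-yl)-1-oxaspiro[2.5]octane
Conditions: Me3S+ I−, KN(SiMe3)2, THF, −10 °C to rt
Reagents that add atoms: trimethylsulfonium iodide ([I-].C[S+](C)C)
Why: Corey–Chaykovsky epoxidation; the irreversibly adding sulfonium ylide takes the carbonyl face opposite the α-dienyl arm and the β-homoprenyl group, so the new CH2 is cis to H-4 and the oxygen cis to the dienyl arm (3S). Removing the ketone here also protects the α-centre from epimerisation in the basic step 16.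

Step 16
Reactants: 26 (3S,4R,5S,6R)-6-[(2Z)-3-bromobut-2-en-1-yl]-5-{[(4-methoxyphenyl)methoxy]methyl}-4-[(3Z)-3-methylhexa-3,5-dien-1-yl]-5-(4-methylpent-3-en-1-yl)-1-oxaspiro[2.5]octane
Product: 28 (1R,3Z,7Z,11R,12S,15S)-15-{[(4-methoxyphenyl)methoxy]methyl}-4,8-dimethyl-15-(4-methylpent-3-en-1-yl)spiro[bicyclo[9.3.1]pentadeca-3,7-diene-12,2'-oxirane], via B-alkyl-9-BBN borane 27 (not isolated)
Conditions: 9-BBN-H, THF, 0 °C to rt; then PdCl2(dppf)·CH2Cl2 (15 mol %), AsPh3, Cs2CO3, DMF/THF/H2O, 50 °C, syringe pump to 1 mM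
Reagents that add atoms: none
Why: 9-BBN adds anti-Markovnikov only to the terminal CH2=CH of the diene (trisubstituted alkenes and the alkenyl bromide are inert), and the primary alkylborane closes the 12-membered ring by intramolecular B-alkyl Suzuki–Miyaura coupling with retention at the alkenyl bromide.

Step 17
Reactants: 28 (1R,3Z,7Z,11R,12S,15S)-15-{[(4-methoxyphenyl)methoxy]methyl}-4,8-dimethyl-15-(4-methylpent-3-en-1-yl)spiro[bicyclo[9.3.1]pentadeca-3,7-diene-12,2'-oxirane]
Product: 29 [(1R,3Z,7Z,11R,12S,15S)-4,8-dimethyl-15-(4-methylpent-3-en-1-yl)spiro[bicyclo[9.3.1]pentadeca-3,7-diene-12,2'-oxiran]-15-yl]methanol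
Conditions: DDQ, CH2Cl2/pH 7 buffer, 0 °C
Reagents that add atoms: none
Why: Oxidative cleavage of the PMB ether under buffered conditions leaves the epoxide and the three trisubstituted alkenes intact.

Step 18
Reactants: 29 [(1R,3Z,7Z,11R,12S,15S)-4,8-dimethyl-15-(4-methylpent-3-en-1-yl)spiro[bicyclo[9.3.1]pentadeca-3,7-diene-12,2'-oxiran]-15-yl]methanol
Product: 30 (1R,3Z,7Z,11R,12S,15S)-4,8-dimethyl-15-(4-methylpent-3-en-1-yl)spiro[bicyclo[9.3.1]pentadeca-3,7-diene-12,2'-oxirane]-15-carbaldehyde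
Conditions: Dess–Martin periodinane, NaHCO3, CH2Cl2, 0 °C to rt
Reagents that add atoms: none
Why: Dess–Martin oxidation of the neopentyl primary alcohol gives the non-enolisable aldehyde; the buffer protects the acid-sensitive spiro-epoxide.

## Compound list

1 | but-2-yn-1-ol | CC#CCO | starting material
2 | sodium alkenylalanate (cyclic 2,5-dihydro-1,2-oxaaluminolate, Al on C-3, two 2-methoxyethoxy groups on Al) | CC1=CCO[Al-]1(OCCOC)OCCOC.[Na+] | intermediate
3 | (2Z)-3-bromobut-2-en-1-ol | C/C(Br)=C/CO | intermediate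
4 | (2Z)-3-bromobut-2-en-1-yl methyl carbonate | C/C(Br)=C/COC(=O)OC | intermediate
5 | cyclohexane-1,3-dione | O=C1CCCC(=O)C1 | starting material
6 | 3-(2-methylpropoxy)cyclohex-2-en-1-one | CC(C)COC1=CC(=O)CCC1 | intermediate
7 | lithium 5-(2-methylpropoxy)cyclohexa-1,5-dien-1-olate | [Li]OC1=CCCC(OCC(C)C)=C1 | intermediate
8 | trimethyl{[5-(2-methylpropoxy)cyclohexa-1,5-dien-1-yl]oxy}silane | C[Si](C)(C)OC1=CCCC(OCC(C)C)=C1 | intermediate
9 | (6R)-6-[(2Z)-3-bromobut-2-en-1-yl]-3-(2-methylpropoxy)cyclohex-2-en-1-one | CC(C)COC1=CC(=O)[C@@H](C/C=C(/C)Br)CC1 | intermediate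
10 | lithium (6R)-6-[(2Z)-3-bromobut-2-en-1-yl]-1-{[(4-methoxyphenyl)methoxy]methyl}-3-(2-methylpropoxy)cyclohex-2-en-1-olate (C-1 epimers) | CC(C)COC1=CC(O[Li])(COCc2ccc(OC)cc2)[C@@H](C/C=C(/C)Br)CC1 | intermediate
11 | (4R)-4-[(2Z)-3-bromobut-2-en-1-yl]-3-{[(4-methoxyphenyl)methoxy]methyl}cyclohex-2-en-1-one | O=C1C=C(COCc2ccc(OC)cc2)[C@@H](C/C=C(/C)Br)CC1 | intermediate
12 | 5-bromo-2-methylpent-2-ene | CC(C)=CCCBr | starting material
13 | (4-methylpent-3-en-1-yl)magnesium bromide | CC(C)=CCC[Mg]Br | intermediate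
14 | {[(3S,4R)-4-[(2Z)-3-bromobut-2-en-1-yl]-3-{[(4-methoxyphenyl)methoxy]methyl}-3-(4-methylpent-3-en-1-yl)cyclohex-1-en-1-yl]oxy}trimethylsilane | C[Si](C)(C)OC1=C[C@](COCc2ccc(OC)cc2)(CCC=C(C)C)[C@@H](C/C=C(/C)Br)CC1 | intermediate
15 | 2-bromoethanol | OCCBr | starting material
16 | 2-bromoethyl trifluoromethanesulfonate | BrCCOS(=O)(=O)C(F)(F)F | intermediate
17 | lithium (3S,4R)-4-[(2Z)-3-bromobut-2-en-1-yl]-3-{[(4-methoxyphenyl)methoxy]methyl}-3-(4-methylpent-3-en-1-yl)cyclohex-1-en-1-olate | [Li]OC1=C[C@](COCc2ccc(OC)cc2)(CCC=C(C)C)[C@@H](C/C=C(/C)Br)CC1 | intermediate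
18 | (2R,3S,4R)-2-(2-bromoethyl)-4-[(2Z)-3-bromobut-2-en-1-yl]-3-{[(4-methoxyphenyl)methoxy]methyl}-3-(4-methylpent-3-en-1-yl)cyclohexan-1-one | O=C1[C@H](CCBr)[C@](COCc2ccc(OC)cc2)(CCC=C(C)C)[C@@H](C/C=C(/C)Br)CC1 | intermediate
19 | ethyl but-2-ynoate | CC#CC(=O)OCC | starting material
20 | ethyl (2Z)-3-iodobut-2-enoate | C/C(I)=C/C(=O)OCC | intermediate
21 | (2Z)-3-iodobut-2-en-1-ol | C/C(I)=C/CO | intermediate
22 | (2Z)-3-iodobut-2-enal | C/C(I)=C/C=O | intermediate
23 | (3Z)-4-iodopenta-1,3-diene | C/C(I)=C/C=C | intermediate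
24 | alkylzinc bromide of 18 (C–ZnBr in place of the primary C–Br) | O=C1[C@H](CC[Zn]Br)[C@](COCc2ccc(OC)cc2)(CCC=C(C)C)[C@@H](C/C=C(/C)Br)CC1 | intermediate
25 | (2R,3S,4R)-4-[(2Z)-3-bromobut-2-en-1-yl]-3-{[(4-methoxyphenyl)methoxy]methyl}-2-[(3Z)-3-methylhexa-3,5-dien-1-yl]-3-(4-methylpent-3-en-1-yl)cyclohexan-1-one | O=C1[C@H](CC/C(C)=C\C=C)[C@](COCc2ccc(OC)cc2)(CCC=C(C)C)[C@@H](C/C=C(/C)Br)CC1 | intermediate
26 | (3S,4R,5S,6R)-6-[(2Z)-3-bromobut-2-en-1-yl]-5-{[(4-methoxyphenyl)methoxy]methyl}-4-[(3Z)-3-methylhexa-3,5-dien-1-yl]-5-(4-methylpent-3-en-1-yl)-1-oxaspiro[2.5]octane | C=C/C=C(/C)CC[C@H]1[C@]2(CO2)CC[C@H](C/C=C(/C)Br)[C@@]1(COCc3ccc(OC)cc3)CCC=C(C)C | intermediate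
27 | B-alkyl-9-BBN borane of 26 (boron on the former terminal diene carbon) | B1(C2CCCC1CCC2)CC/C=C(/C)CC[C@H]1[C@]2(CO2)CC[C@H](C/C=C(/C)Br)[C@@]1(COCc3ccc(OC)cc3)CCC=C(C)C | intermediate
28 | (1R,3Z,7Z,11R,12S,15S)-15-{[(4-methoxyphenyl)methoxy]methyl}-4,8-dimethyl-15-(4-methylpent-3-en-1-yl)spiro[bicyclo[9.3.1]pentadeca-3,7-diene-12,2'-oxirane] | CC(C)=CCC[C@]1(COCc3ccc(OC)cc3)[C@H]2C/C=C(/C)CC/C=C(/C)CC[C@H]1[C@@]1(CC2)CO1 | intermediate
29 | [(1R,3Z,7Z,11R,12S,15S)-4,8-dimethyl-15-(4-methylpent-3-en-1-yl)spiro[bicyclo[9.3.1]pentadeca-3,7-diene-12,2'-oxiran]-15-yl]methanol | CC(C)=CCC[C@]1(CO)[C@H]2C/C=C(/C)CC/C=C(/C)CC[C@H]1[C@@]1(CC2)CO1 | intermediate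
30 | (1R,3Z,7Z,11R,12S,15S)-4,8-dimethyl-15-(4-methylpent-3-en-1-yl)spiro[bicyclo[9.3.1]pentadeca-3,7-diene-12,2'-oxirane]-15-carbaldehyde (CNP0283574.1) | CC(C)=CCC[C@]1(C=O)[C@H]2C/C=C(/C)CC/C=C(/C)CC[C@H]1[C@@]1(CC2)CO1 | target

## Step count and risks

Total steps: 18. Longest linear sequence: 11 steps (3, 4, 5, 6, 7, 9, 14, 15, 16, 17, 18; the line through steps 1 and 2 is equally long), i.e. 11/18, below two thirds. The diene branch (steps 10 to 13) joins at step 14 and the triflate (step 8) at step 9.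

The three steps most likely to fail:

Step 5 (the proposed new asymmetric allylation). Risks are low ee at a tertiary α′ centre, palladium insertion into the alkenyl C–Br bond, and loss of Z geometry. Fallback with known chemistry (Enders hydrazone alkylation), setting out from 5 and 3 and returning at 11: 5 is mono-ketalised (ethane-1,2-diol, TsOH, benzene, Dean–Stark) to 1,4-dioxaspiro[4.5]decan-7-one F1 and condensed with (R)-1-amino-2-(methoxymethyl)pyrrolidine (RAMP) to the hydrazone F2. Alcohol 3 is converted (CBr4, PPh3, CH2Cl2, 0 °C) into (2Z)-1,3-dibromobut-2-ene F3. F2 is deprotonated at the unhindered C-8 with LiN(i-Pr)2 (THF, 0 °C) to the lithium azaenolate F4 and alkylated with F3 at −95 °C to the (8R) hydrazone F5. RAMP is the antipode expected to give this sense, by analogy with 2-alkylcyclohexanones. Buffered aqueous CuCl2 releases the (8R) ketone F6. Addition of PMBOCH2Li/CeCl3 gives the alkoxide F7, and 1 M HCl work-up hydrolyses the ketal and dehydrates the β-hydroxy ketone to give 11.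

Step 9 (alkylation of a hindered enolate next to a quaternary carbon with a hard triflate). Risks are O-alkylation, proton transfer and loss of the 2,4-trans selectivity. Fallback, setting out from 14 and returning at 18: enolate 17 (MeLi on 14) is alkylated with the soft and far more reactive methyl bromoacetate (THF, −78 °C) to the keto ester F8. LiAlH4 (THF, 0 °C) gives the diol F9. CBr4/PPh3 at −20 °C brominates only the primary hydroxyl to give the bromo alcohol F10, and Dess–Martin oxidation restores the ketone, giving 18.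

Step 16 (12-membered ring closure across trans-disposed arms, with the CH2OPMB group on the one-carbon bridge). Risks are slow transmetalation, oligomers, protodeboronation and incomplete regiocontrol in the diene hydroboration. Fallback, setting out from 26 and returning at 28, closes the same bond by nickel-catalysed reductive cross-electrophile coupling under neutral conditions: borane 27 is oxidised (NaBO3·4H2O) to the primary alcohol F11 and converted (I2, PPh3, imidazole, CH2Cl2, 0 °C) into the primary iodide F12. F12 is cyclised with NiBr2(CH3OCH2CH2OCH3)/4,4'-di-tert-butyl-2,2'-bipyridine, Mn powder and NaI in DMA at 2 mM to give 28.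

## Further compounds

F1 | step 5 | 1,4-dioxaspiro[4.5]decan-7-one | O=C1CCCC2(C1)OCCO2
F2 | step 5 | N-[(2R)-2-(methoxymethyl)pyrrolidin-1-yl]-1,4-dioxaspiro[4.5]decan-7-imine (RAMP hydrazone) | COC[C@H]1CCCN1N=C1CCCC2(C1)OCCO2
F3 | step 5 | (2Z)-1,3-dibromobut-2-ene | C/C(Br)=C/CBr
F4 | step 5 | lithium azaenolate of F2 (C-7/C-8 ene-hydrazide) | COC[C@H]1CCCN1N([Li])C1=CCCC2(C1)OCCO2
F5 | step 5 | (8R)-8-[(2Z)-3-bromobut-2-en-1-yl]-N-[(2R)-2-(methoxymethyl)pyrrolidin-1-yl]-1,4-dioxaspiro[4.5]decan-7-imine | COC[C@H]1CCCN1N=C1[C@@H](C/C=C(/C)Br)CCC2(C1)OCCO2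
F6 | step 5 | (8R)-8-[(2Z)-3-bromobut-2-en-1-yl]-1,4-dioxaspiro[4.5]decan-7-one | O=C1[C@@H](C/C=C(/C)Br)CCC2(C1)OCCO2
F7 | step 5 | lithium (8R)-8-[(2Z)-3-bromobut-2-en-1-yl]-7-{[(4-methoxyphenyl)methoxy]methyl}-1,4-dioxaspiro[4.5]decan-7-olate (C-7 epimers) | [Li]OC1(COCc3ccc(OC)cc3)[C@@H](C/C=C(/C)Br)CCC2(C1)OCCO2
F8 | step 9 | methyl 2-[(1R,2S,3R)-3-[(2Z)-3-bromobut-2-en-1-yl]-2-{[(4-methoxyphenyl)methoxy]methyl}-2-(4-methylpent-3-en-1-yl)-6-oxocyclohexyl]acetate | O=C1[C@H](CC(=O)OC)[C@](COCc2ccc(OC)cc2)(CCC=C(C)C)[C@@H](C/C=C(/C)Br)CC1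
F9 | step 9 | diol from F8: ring carbinol (C-1 epimers) and 2-hydroxyethyl arm | OC1[C@H](CCO)[C@](COCc2ccc(OC)cc2)(CCC=C(C)C)[C@@H](C/C=C(/C)Br)CC1
F10 | step 9 | bromo alcohol from F9: ring carbinol (C-1 epimers) and 2-bromoethyl arm | OC1[C@H](CCBr)[C@](COCc2ccc(OC)cc2)(CCC=C(C)C)[C@@H](C/C=C(/C)Br)CC1
F11 | step 16 | primary alcohol from 27: (3Z)-6-hydroxy-3-methylhex-3-en-1-yl arm on the oxaspiro core of 26 | OCC/C=C(/C)CC[C@H]1[C@]2(CO2)CC[C@H](C/C=C(/C)Br)[C@@]1(COCc3ccc(OC)cc3)CCC=C(C)C
F12 | step 16 | primary iodide from F11: (3Z)-6-iodo-3-methylhex-3-en-1-yl arm on the oxaspiro core of 26 | ICC/C=C(/C)CC[C@H]1[C@]2(CO2)CC[C@H](C/C=C(/C)Br)[C@@]1(COCc3ccc(OC)cc3)CCC=C(C)C
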